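**Conventions and remarks on the chemistry**

- Unit 1 is the top flavan (linked through C4), unit 2 the middle one, unit 3 the terminal one. "4β" means that the C4 substituent is trans to the C3 oxygen and trans to the C2 aryl group. Bn = benzyl; TBG = 3,4,5-tris(benzyloxy)benzoyl.
- Assumption: 4, 10 and 12 are catalogue chemicals and are used as bought.
- Assumption: two bromine atoms on ring A of unit 1 (C6, C8) and one on C8 of unit 2 are carried as spectator groups through the key step and leave in the last step.
- Assumption: in step 13 the sense of induction is assigned by the usual mnemonic for RuCl(arene)(TsDPEN) catalysts, with the branched, oxygenated C2 side of the ketone in the place of the aryl group of an aryl alkyl ketone. The enantiomeric complex is the direct remedy if the sense proves opposite.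

## Analysis of the target

The target is a linear procyanidin trimer in which every unit is (−)-epicatechin 3-O-gallate. It has three 2-arylchroman (flavan) cores, each with a 3,4-dihydroxyphenyl ring B at C2 and a 3,4,5-trihydroxybenzoyl ester on O3. Unit 1 is bonded through C4 to C6 of ring A of unit 2, unit 2 through C4 to C8 of ring A of unit 3, and unit 3 ends the chain with a C4 methylene. There are eight stereocentres: C2 and C3 of each unit are R,R with aryl group and ester oxygen cis, and C4 of units 1 and 2 carries the next unit 4β. The free compound has twenty-one phenolic hydroxyls that oxidise in air and base, three esters that can migrate or hydrolyse, C2 centres that epimerise in base, and two doubly benzylic interflavan bonds that break in acid. All phenols therefore travel as benzyl ethers and are freed last under neutral conditions. The hard points are the first interflavan bond, which must go to the hindered C6 of unit 2 and not to C8, the 3,4-trans geometry at two crowded benzylic carbons, and joining three units without self-condensation. The strategy rests on ring C of unit 3: C4 is a methylene bonded to C4a of the phloroglucinol-type ring A, the neighbouring C3 is oxygenated, and O1 links C2 to C8a. This is the pattern left when the terminal carbon of a 2-methoxyallyl aryl ether is bonded oxidatively to the arene carbon ortho to the ether oxygen and the enol ether carbon ends as a ketal.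

## Retrosynthetic reasoning

Target 22 is traced back to its fully benzylated form 21, which still carries the three aryl bromine atoms. The cut is made at the twenty-one benzylic C–O bonds and the three C–Br bonds because one neutral hydrogenolysis removes both kinds of group and exposes the sensitive polyphenol only at the end.

21 is cut at the ester bond on O3 of unit 3 into alcohol 20 and acid 4. The two other gallates are placed at the monomer stage, where the C3 hydroxyl is easy to acylate and where the ester then helps each C4 substitution to go trans. Only the hydroxyl that the route itself creates is acylated late.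

The C3–H bond of unit 3 in 20 leads back to ketone 19, and 19 to its dimethyl ketal 18. C2 of the flavan-3-one is α to the carbonyl, benzylic and oxygen-bearing, so it equilibrates. One catalyst-controlled reduction can then fix C2 and C3 together as cis-(2R,3R), and the ether carbon needs no control earlier.

The key disconnection is the C4–C4a bond of unit 3 in 18. Cutting it opens ring C and gives the 1-aryl-2-methoxyallyl aryl ether 16 and 17. The cut is made there because unit 3 then shrinks to a flat phenol cap on unit 2, and because the cap has only one free carbon ortho to the ether oxygen, so closure can only give the 4→8 pattern. The forward anodic step must form the C–C bond, close the ring and deliver C3 at the ketone oxidation level.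

The aryl ether bond O1–C2 of 16 is cut into phenol 11 and allylic alcohol 15. 15 is cut at C2–C3 into aldehyde 12 and the acyl anion equivalent 14, made from 13. The forward etherification has to alkylate a hindered phenol at a secondary benzylic carbon without acid, which the enol ether would not survive.

11 is cut at the bond between C4 of unit 2 and the cap into dimer 9, which carries a benzylthio leaving group on that carbon, and phenol 10. In 10 two of the three oxygens are already benzylated, so exactly one free hydroxyl ends up ortho to the new bond and no later differentiation of three phenols is needed. The forward reaction must alkylate 10 at a carbon next to its hydroxyl and from the face trans to the C3 gallate.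

The 4→6 bond of 9 is cut into electrophile 6 and nucleophile 8. Three bromine atoms serve this step: two on ring A of 6, so that the electrophile has no nucleophilic carbon and cannot oligomerise, and one on C8 of 8, so that C6 is the only position left. The leaving groups are orthogonal: an ether on 6 that a hard silyl Lewis acid ionises, and a sulfide on 8 that survives it and answers to a soft thiophile in the next coupling. The bromines stay on, lower the electron density of rings A of units 1 and 2 during the anodic step, and leave in the final hydrogenolysis.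

6 and 8 both come from 5, by bromination and, for 8, exchange of the C4 ether for the sulfide. 5 comes from 3 and 4 by esterification, 3 from 2 by oxidative functionalisation of C4, and 2 from 1. Six of the eight stereocentres thus derive from the chiral pool: C2 and C3 of units 1 and 2 directly, and the two C4 centres by induction from C3.

## Alternatives that were turned down

**Alternative 1:** The bond between C4 of unit 1 and C6 of unit 2 is made by aryne chemistry before either ring C exists.
- Forward key step: fluoride releases a 3,5-dioxygenated aryne from the ortho-silylaryl triflate A1. The carboxylate of the open-chain unit 1 acid A2 (C2 and C3 in place, ring A attached only through O1) adds through oxygen to the aryne carbon remote from the benzyloxy group. The aryl anion then takes over the acyl carbon, giving the ortho-hydroxyaryl ketone A3, whose acyl carbon is the future C4 of unit 1.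
- For: the 4→6 connectivity is fixed by the insertion itself, since the acyl group must land between two oxygens. No blocking halogen and no sluggish C6 nucleophile are needed. On this point it is stronger than the chosen route.
- Against: the acyl shift competes with plain O-arylation and is least favourable for an α-branched, α-acyloxy acid. In A3 the C3 hydrogen is α to the new ketone with the aryloxy group β, so the basic medium can epimerise C3 or expel the aryloxide. After the key step, ring C of unit 1 (with C4 to be set trans), all of ring C of unit 2 with three stereocentres, and all of unit 3 remain to be built.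
- Comparison: the chosen strategy takes units 1 and 2 with their rings and six stereocentres from 1 and builds one ring only, so it is much shorter. It gives up the built-in regiocontrol and buys it back with three bromine atoms.

**Alternative 2:** Ring A of unit 2 is disconnected across C6–C7 and C5–C4a and grown on unit 1 by a Danheiser benzannulation.
- Forward key step: heating 3-(allyloxy)cyclobutenone A4 with the 4β-(triisopropylsilyloxyethynyl)flavan A5 opens the cyclobutenone to a vinylketene, which adds to the ynol ether. Ring opening and 6π closure give phenol A6, the unit 1 core with a new phloroglucinol ring at C4 bearing a free hydroxyl, a silyl ether and an allyl ether.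
- For: the aryl–C4 bond is never made by a Friedel–Crafts step. The ring arrives with three distinguishable oxygens and with the attachment carbon between two of them. On regiochemistry at this junction it is as strong as or stronger than the chosen route.
- Against: A5 needs a multistep homologation at the C4 stereocentre and an ynol silyl ether that must survive until thermolysis. The benzannulation runs hot, and its ketene intermediates can be intercepted by the electron-rich rings. O3 is a silyl ether, so the gallate must still be exchanged in. Ring C of unit 2 and unit 3 must then be made from scratch on a phenol whose two free ring carbons need differentiation.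
- Comparison: it spends its key step on a ring that epicatechin already contains, whereas the chosen route spends it on the one ring that must be built.

**Alternative 3:** Ring C of unit 1 is cut into three pieces: phenol 10 (ring A), the symmetric aldehyde A7 (C4 with the future ring A of unit 2) and the Z-enol gallate A8 (C2, C3, ring B and the ester).
- Forward key step: under a chiral Brønsted acid, 10 adds through its ortho carbon to A7, water is lost to give an ortho-quinone methide, and A8 closes onto it in a hetero-Diels–Alder sense. C4–C4a, C3–C4 and O1–C2 form in one flask to give A9.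
- For: it has the highest bond economy of the four plans (three bonds, one ring and three stereocentres of unit 1 at once, gallate included). The ring attached at C4 is symmetric, so the later 4→6 connectivity follows from symmetry. On both points it beats the chosen route.
- Against: enol esters are weak 2π partners for quinone methides, and the aryl group and the ester oxygen polarise A8 in opposite directions, so regiochemistry is open. The 2,3-cis-3,4-trans array needs both an endo/exo preference and absolute control on a methide flanked by two benzyloxy groups. 10 must react ortho and not para to its hydroxyl. The product still lacks ring C of unit 2 and all of unit 3.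
- Comparison: the chosen route settles the stereochemistry of units 1 and 2 by starting from 1 and has a single new ring to make, at the price of a less inventive assembly of unit 1.

Key step: step 11

## Steps

**Step 1**
Reactants: 1 (−)-epicatechin
Product: 2 5,7,3′,4′-tetra-O-benzyl-(−)-epicatechin
Conditions: BnBr (4.4 equiv), K2CO3, DMF, 0 °C → rt
Reagents that add atoms: benzyl bromide, BrCc1ccccc1
Why: Williamson ether synthesis; the four phenols are alkylated while the aliphatic C3 hydroxyl stays free under carbonate. Low temperature limits C-benzylation and C2 epimerisation.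

**Step 2**
Reactants: 2 5,7,3′,4′-tetra-O-benzyl-(−)-epicatechin
Product: 3 (2R,3R,4S)-5,7,3′,4′-tetra-O-benzyl-4-(2-ethoxyethoxy)flavan-3-ol (4β ether)
Conditions: DDQ (2 equiv), 2-ethoxyethanol (5 equiv), CH2Cl2, rt
Reagents that add atoms: 2-ethoxyethanol, CCOCCO
Why: DDQ abstracts hydride from C4, the benzylic position activated by ring A (oxidative benzylic etherification). The alcohol adds to the C4 cation trans to the C3 hydroxyl, which sets the 4β configuration.

**Step 3**
Reactants: 3 (2R,3R,4S)-5,7,3′,4′-tetra-O-benzyl-4-(2-ethoxyethoxy)flavan-3-ol; 4 3,4,5-tris(benzyloxy)benzoic acid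
Product: 5 (2R,3R,4S)-5,7,3′,4′-tetra-O-benzyl-4-(2-ethoxyethoxy)flavan-3-yl 3,4,5-tris(benzyloxy)benzoate
Conditions: DCC, DMAP, CH2Cl2, 0 °C → rt
Reagents that add atoms: none
Why: Steglich esterification of the secondary C3 hydroxyl. The neutral conditions leave the acid-labile C4 ether untouched.

**Step 4**
Reactants: 5 4β-(2-ethoxyethoxy) gallate
Product: 6 6,8-dibromo derivative of 5 (bromine on both free carbons of ring A)
Conditions: NBS (2.2 equiv), CH2Cl2, −20 °C → rt
Reagents that add atoms: N-bromosuccinimide, O=C1CCC(=O)N1Br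
Why: Electrophilic aromatic bromination; the phloroglucinol-type ring A is much more nucleophilic than the catechol and gallate rings, so both of its free positions react. The future electrophile then has no nucleophilic carbon left.

**Step 5**
Reactants: 5 4β-(2-ethoxyethoxy) gallate
Product: 7 8-bromo derivative of 5
Conditions: NBS (1.0 equiv), CH2Cl2, −78 °C → −40 °C
Reagents that add atoms: N-bromosuccinimide, O=C1CCC(=O)N1Br
Why: Electrophilic aromatic bromination with one equivalent at low temperature should go to C8, which is flanked by only one benzyloxy group. C6 is left as the single free nucleophilic carbon.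

**Step 6**
Reactants: 7 8-bromo-4β-(2-ethoxyethoxy) gallate
Product: 8 (2R,3S)-5,7,3′,4′-tetra-O-benzyl-4β-(benzylthio)-8-bromoflavan-3-yl 3,4,5-tris(benzyloxy)benzoate (sulfide trans to the ester)
Conditions: BnSH (5 equiv), TMSOTf (0.1 equiv), CH2Cl2, −78 °C
Reagents that add atoms: phenylmethanethiol (benzyl mercaptan), SCc1ccccc1
Why: Lewis acid-catalysed ionisation of the C4 ether and capture of the cation by the thiol (thiolysis-type SN1 exchange). Attack trans to the C3 ester gives the 4β sulfide, and the excess of thiol outruns self-condensation.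

**Step 7**
Reactants: 6 6,8-dibromo-4β-(2-ethoxyethoxy) gallate; 8 8-bromo-4β-(benzylthio) gallate
Product: 9 dimer: unit 1 (6,8-dibromo, 3-O-TBG)-(4β→6)-unit 2 (8-bromo, 3-O-TBG, 4β-benzylthio), all phenols benzylated
Conditions: 8 (2 equiv), TMSOTf (0.2 equiv), 4 Å MS, CH2Cl2, −78 °C → −30 °C, slow addition of 6; Et3N quench
Reagents that add atoms: none
Why: Friedel–Crafts-type interflavan coupling; the oxophilic silyl triflate ionises only the C4 ether of 6 and leaves the soft sulfide of 8. 6 cannot self-condense and 8 offers only C6. Attack trans to the C3 gallate, assisted by acyloxonium participation, sets 4β at unit 1.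

**Step 8**
Reactants: 9 4β→6 dimer with 4β-benzylthio on unit 2; 10 3,5-bis(benzyloxy)phenol
Product: 11 dimer of 9 in which C4 of unit 2 carries 4β a 2,4-bis(benzyloxy)-6-hydroxyphenyl cap
Conditions: 10 (5 equiv), AgBF4 (2.5 equiv), THF, 0 °C → rt, dark
Reagents that add atoms: none
Why: Thiophilic activation of the sulfide by AgBF4 followed by Friedel–Crafts capture by the phenol. C-alkylation is expected ortho to the free hydroxyl, the position flanked by OH and OBn and not by two OBn, and any O-alkylation is reversible under the acid formed. Attack trans to the gallate sets 4β at unit 2.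

**Step 9**
Reactants: 12 3,4-bis(benzyloxy)benzaldehyde; 13 methyl vinyl ether
Product: 15 1-[3,4-bis(benzyloxy)phenyl]-2-methoxyprop-2-en-1-ol (racemic), via 1-methoxyvinyllithium 14 (not isolated)
Conditions: 13, t-BuLi, THF, −78 °C → 0 °C; then 12, −78 °C; H2O/NaHCO3 work-up
Reagents that add atoms: none
Why: α-Lithiation of the vinyl ether gives the acyl anion equivalent, which adds 1,2 to the aldehyde. The carbinol centre is racemic, which is acceptable because that carbon is equilibrated after the key step.

**Step 10**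
Reactants: 11 capped dimer phenol; 15 1-[3,4-bis(benzyloxy)phenyl]-2-methoxyprop-2-en-1-ol
Product: 16 dimer whose cap is 2,4-bis(benzyloxy)-6-{1-[3,4-bis(benzyloxy)phenyl]-2-methoxyallyloxy}phenyl (both configurations of the ether carbon)
Conditions: 15 (3 equiv), PPh3, DIAD, THF (concentrated), 0 °C → rt; chromatography on Et3N-treated silica
Reagents that add atoms: none
Why: Mitsunobu etherification; the phenol is the only acidic group in 11. The activated alcohol has no β-hydrogen, so elimination is excluded, and the electron-rich enol ether terminus disfavours SN2′ attack.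

**Step 11**
Reactants: 16 2-methoxyallyl aryl ether of the capped dimer; 17 methanol
Product: 18 trimer in which unit 3 is the 5,7,3′,4′-tetra-O-benzylflavan-3-one dimethyl ketal bonded through C8 to C4 of unit 2 (C2 of unit 3 both configurations)
Conditions: reticulated vitreous carbon anode, Pt cathode, undivided cell, constant current at low current density (2.0–2.2 F/mol), Et4NOTs (0.1 M), 2,6-lutidine (6 equiv), MeOH–CH2Cl2 1:4, 0 °C → rt
Reagents that add atoms: methanol (compound 17), CO
Why: Proposed new method: the closest known reaction type is the anodic coupling of enol ether radical cations with electron-rich arenes to six-membered rings with methanol capture of the oxocarbenium ion; new here is the endo mode on a 2-methoxyallyl aryl ether, which puts the ketal carbon inside the ring. Removal of one electron from the enol ether–trialkoxyarene pair gives a radical cation that is electrophilic at the terminal CH2, and the cap carbon ortho to the ether oxygen (future C4a) attacks it, forming C4–C4a and an α-methoxy radical at C3. Loss of the ring proton to 2,6-lutidine restores aromaticity, the α-methoxy radical gives up a second electron, and methanol adds to the oxocarbenium ion to give the dimethyl ketal, while methanol is reduced to hydrogen at the cathode. Ring C of unit 3 closes 6-endo-trig with respect to the enol ether; the other free cap carbon is para to the ether oxygen and out of reach, so the 4→8 pattern follows from the substrate. No stereocentre is fixed, since C3 becomes a ketal carbon and C2 stays a mixture that is equilibrated in step 13. The step needs chemoselectivity for the enol ether and cap ring over rings A of units 1 and 2 with their doubly benzylic C4–H bonds and over the catechol ethers. The three bromine atoms raise the oxidation potential of rings A of units 1 and 2, and the intramolecular six-membered trapping should be fast. Low current density, about two faradays per mole and the lutidine buffer are meant to hold back over-oxidation and hydrolysis of the enol ether.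

**Step 12**
Reactants: 18 trimer with unit 3 as dimethyl ketal
Product: 19 trimer with unit 3 as the flavan-3-one (C2 of unit 3 both configurations)
Conditions: CF3CO2H–H2O (9:1), CH2Cl2, 0 °C, short reaction time; used directly
Reagents that add atoms: water, O
Why: Acid-catalysed ketal hydrolysis. The interflavan bonds are shielded by the deactivating C3 esters and ring A bromines, and cold, brief exposure limits their cleavage. The ketone is used at once because C2 is enolisable and air-sensitive.

**Step 13**
Reactants: 19 trimer with unit 3 as flavan-3-one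
Product: 20 trimer with unit 3 as (2R,3R)-5,7,3′,4′-tetra-O-benzylflavan-3-ol (2,3-cis), free hydroxyl at C3
Conditions: RuCl(p-cymene)[(R,R)-TsDPEN] (5 mol %), HCO2H–Et3N (1:1), CH2Cl2, 30 °C, argon
Reagents that add atoms: none
Why: Noyori-type asymmetric transfer hydrogenation with dynamic kinetic resolution; C2 (α to the carbonyl, benzylic, oxygen-bearing) epimerises through the enol under the amine buffer. The (R,R) catalyst should deliver hydride to the carbonyl face that gives 3R, and hydride enters anti to the C2 aryl group, so only the 2R epimer is reduced and the 2,3-cis (2R,3R) unit results.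

**Step 14**
Reactants: 20 trimer with free C3 hydroxyl on unit 3; 4 3,4,5-tris(benzyloxy)benzoic acid
Product: 21 fully benzylated, tribrominated trimer tris-gallate (3-O-TBG on all three units)
Conditions: DCC, DMAP, CH2Cl2, rt
Reagents that add atoms: none
Why: Steglich esterification of the only free hydroxyl, which sits on the terminal and least hindered unit.

**Step 15**
Reactants: 21 protected trimer tris-gallate
Product: 22 epicatechin 3-O-gallate-(4β→6)-epicatechin 3-O-gallate-(4β→8)-epicatechin 3-O-gallate (target, CNP0183218.1)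
Conditions: H2 (1 atm), Pd(OH)2/C, NaOAc (3.3 equiv), THF–MeOH–H2O, rt; filtration under argon, lyophilisation
Reagents that add atoms: none
Why: Catalytic hydrogenolysis cleaves the twenty-one benzyl ethers and hydrodehalogenates the three aryl bromides. Acetate buffers the HBr so that the interflavan bonds and gallates survive, and no stereocentre is touched.

## Compound list

1 | (−)-epicatechin | O[C@@H]1Cc2c(O)cc(O)cc2O[C@@H]1c1ccc(O)c(O)c1 | starting material
2 | 5,7,3′,4′-tetra-O-benzyl-(−)-epicatechin | O[C@@H]1Cc2c(OCc5ccccc5)cc(OCc5ccccc5)cc2O[C@@H]1c6ccc(OCc5ccccc5)c(OCc5ccccc5)c6 | intermediate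
3 | (2R,3R,4S)-5,7,3′,4′-tetra-O-benzyl-4-(2-ethoxyethoxy)flavan-3-ol | O[C@@H]1[C@@H](OCCOCC)c2c(OCc5ccccc5)cc(OCc5ccccc5)cc2O[C@@H]1c6ccc(OCc5ccccc5)c(OCc5ccccc5)c6 | intermediate
4 | 3,4,5-tris(benzyloxy)benzoic acid | OC(=O)c1cc(OCc2ccccc2)c(OCc2ccccc2)c(OCc2ccccc2)c1 | starting material
5 | (2R,3R,4S)-5,7,3′,4′-tetra-O-benzyl-4-(2-ethoxyethoxy)flavan-3-yl 3,4,5-tris(benzyloxy)benzoate | O=C(O[C@@H]1[C@@H](OCCOCC)c2c(OCc5ccccc5)cc(OCc5ccccc5)cc2O[C@@H]1c6ccc(OCc5ccccc5)c(OCc5ccccc5)c6)c6cc(OCc5ccccc5)c(OCc5ccccc5)c(OCc5ccccc5)c6 | intermediate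
6 | 6,8-dibromo derivative of 5 | O=C(O[C@@H]1[C@@H](OCCOCC)c2c(OCc5ccccc5)c(Br)c(OCc5ccccc5)c(Br)c2O[C@@H]1c6ccc(OCc5ccccc5)c(OCc5ccccc5)c6)c6cc(OCc5ccccc5)c(OCc5ccccc5)c(OCc5ccccc5)c6 | intermediate
7 | 8-bromo derivative of 5 | O=C(O[C@@H]1[C@@H](OCCOCC)c2c(OCc5ccccc5)cc(OCc5ccccc5)c(Br)c2O[C@@H]1c6ccc(OCc5ccccc5)c(OCc5ccccc5)c6)c6cc(OCc5ccccc5)c(OCc5ccccc5)c(OCc5ccccc5)c6 | intermediate
8 | (2R,3S)-5,7,3′,4′-tetra-O-benzyl-4β-(benzylthio)-8-bromoflavan-3-yl 3,4,5-tris(benzyloxy)benzoate | O=C(O[C@@H]1[C@@H](SCc5ccccc5)c2c(OCc5ccccc5)cc(OCc5ccccc5)c(Br)c2O[C@@H]1c6ccc(OCc5ccccc5)c(OCc5ccccc5)c6)c6cc(OCc5ccccc5)c(OCc5ccccc5)c(OCc5ccccc5)c6 | intermediate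
9 | dimer: unit 1 (6,8-dibromo, 3-O-TBG)-(4β→6)-unit 2 (8-bromo, 3-O-TBG, 4β-benzylthio) | O=C(O[C@@H]1[C@@H](c2c(OCc5ccccc5)c(Br)c3c(c2OCc5ccccc5)[C@H](SCc5ccccc5)[C@@H](OC(=O)c6cc(OCc5ccccc5)c(OCc5ccccc5)c(OCc5ccccc5)c6)[C@@H](c6ccc(OCc5ccccc5)c(OCc5ccccc5)c6)O3)c2c(OCc5ccccc5)c(Br)c(OCc5ccccc5)c(Br)c2O[C@@H]1c6ccc(OCc5ccccc5)c(OCc5ccccc5)c6)c6cc(OCc5ccccc5)c(OCc5ccccc5)c(OCc5ccccc5)c6 | intermediate
10 | 3,5-bis(benzyloxy)phenol | Oc1cc(OCc2ccccc2)cc(OCc2ccccc2)c1 | starting material
11 | dimer with 4β-[2,4-bis(benzyloxy)-6-hydroxyphenyl] cap on C4 of unit 2 | O=C(O[C@@H]1[C@@H](c2c(OCc5ccccc5)c(Br)c3c(c2OCc5ccccc5)[C@H](c2c(OCc5ccccc5)cc(OCc5ccccc5)cc2O)[C@@H](OC(=O)c6cc(OCc5ccccc5)c(OCc5ccccc5)c(OCc5ccccc5)c6)[C@@H](c6ccc(OCc5ccccc5)c(OCc5ccccc5)c6)O3)c2c(OCc5ccccc5)c(Br)c(OCc5ccccc5)c(Br)c2O[C@@H]1c6ccc(OCc5ccccc5)c(OCc5ccccc5)c6)c6cc(OCc5ccccc5)c(OCc5ccccc5)c(OCc5ccccc5)c6 | intermediate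
12 | 3,4-bis(benzyloxy)benzaldehyde | O=Cc1ccc(OCc2ccccc2)c(OCc2ccccc2)c1 | starting material
13 | methyl vinyl ether | COC=C | starting material
14 | 1-methoxyvinyllithium | [Li]C(=C)OC | intermediate (not isolated)
15 | 1-[3,4-bis(benzyloxy)phenyl]-2-methoxyprop-2-en-1-ol (racemic) | OC(C(OC)=C)c1ccc(OCc2ccccc2)c(OCc2ccccc2)c1 | intermediate
16 | dimer whose cap is 2,4-bis(benzyloxy)-6-{1-[3,4-bis(benzyloxy)phenyl]-2-methoxyallyloxy}phenyl (key-step precursor) | O=C(O[C@@H]1[C@@H](c2c(OCc5ccccc5)c(Br)c3c(c2OCc5ccccc5)[C@H](c2c(OCc5ccccc5)cc(OCc5ccccc5)cc2OC(c6ccc(OCc5ccccc5)c(OCc5ccccc5)c6)C(OC)=C)[C@@H](OC(=O)c6cc(OCc5ccccc5)c(OCc5ccccc5)c(OCc5ccccc5)c6)[C@@H](c6ccc(OCc5ccccc5)c(OCc5ccccc5)c6)O3)c2c(OCc5ccccc5)c(Br)c(OCc5ccccc5)c(Br)c2O[C@@H]1c6ccc(OCc5ccccc5)c(OCc5ccccc5)c6)c6cc(OCc5ccccc5)c(OCc5ccccc5)c(OCc5ccccc5)c6 | intermediate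
17 | methanol | CO | starting material
18 | trimer with unit 3 as flavan-3-one dimethyl ketal (key-step product) | O=C(O[C@@H]1[C@@H](c2c(OCc5ccccc5)c(Br)c3c(c2OCc5ccccc5)[C@H](c2c(OCc5ccccc5)cc(OCc5ccccc5)c4c2OC(c6ccc(OCc5ccccc5)c(OCc5ccccc5)c6)C(OC)(OC)C4)[C@@H](OC(=O)c6cc(OCc5ccccc5)c(OCc5ccccc5)c(OCc5ccccc5)c6)[C@@H](c6ccc(OCc5ccccc5)c(OCc5ccccc5)c6)O3)c2c(OCc5ccccc5)c(Br)c(OCc5ccccc5)c(Br)c2O[C@@H]1c6ccc(OCc5ccccc5)c(OCc5ccccc5)c6)c6cc(OCc5ccccc5)c(OCc5ccccc5)c(OCc5ccccc5)c6 | intermediate
19 | trimer with unit 3 as flavan-3-one | O=C(O[C@@H]1[C@@H](c2c(OCc5ccccc5)c(Br)c3c(c2OCc5ccccc5)[C@H](c2c(OCc5ccccc5)cc(OCc5ccccc5)c4c2OC(c6ccc(OCc5ccccc5)c(OCc5ccccc5)c6)C(=O)C4)[C@@H](OC(=O)c6cc(OCc5ccccc5)c(OCc5ccccc5)c(OCc5ccccc5)c6)[C@@H](c6ccc(OCc5ccccc5)c(OCc5ccccc5)c6)O3)c2c(OCc5ccccc5)c(Br)c(OCc5ccccc5)c(Br)c2O[C@@H]1c6ccc(OCc5ccccc5)c(OCc5ccccc5)c6)c6cc(OCc5ccccc5)c(OCc5ccccc5)c(OCc5ccccc5)c6 | intermediate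
20 | trimer with unit 3 as (2R,3R)-flavan-3-ol, free C3 hydroxyl | O=C(O[C@@H]1[C@@H](c2c(OCc5ccccc5)c(Br)c3c(c2OCc5ccccc5)[C@H](c2c(OCc5ccccc5)cc(OCc5ccccc5)c4c2O[C@H](c6ccc(OCc5ccccc5)c(OCc5ccccc5)c6)[C@H](O)C4)[C@@H](OC(=O)c6cc(OCc5ccccc5)c(OCc5ccccc5)c(OCc5ccccc5)c6)[C@@H](c6ccc(OCc5ccccc5)c(OCc5ccccc5)c6)O3)c2c(OCc5ccccc5)c(Br)c(OCc5ccccc5)c(Br)c2O[C@@H]1c6ccc(OCc5ccccc5)c(OCc5ccccc5)c6)c6cc(OCc5ccccc5)c(OCc5ccccc5)c(OCc5ccccc5)c6 | intermediate
21 | fully benzylated, tribrominated trimer tris-gallate | O=C(O[C@@H]1[C@@H](c2c(OCc5ccccc5)c(Br)c3c(c2OCc5ccccc5)[C@H](c2c(OCc5ccccc5)cc(OCc5ccccc5)c4c2O[C@H](c6ccc(OCc5ccccc5)c(OCc5ccccc5)c6)[C@H](OC(=O)c6cc(OCc5ccccc5)c(OCc5ccccc5)c(OCc5ccccc5)c6)C4)[C@@H](OC(=O)c6cc(OCc5ccccc5)c(OCc5ccccc5)c(OCc5ccccc5)c6)[C@@H](c6ccc(OCc5ccccc5)c(OCc5ccccc5)c6)O3)c2c(OCc5ccccc5)c(Br)c(OCc5ccccc5)c(Br)c2O[C@@H]1c6ccc(OCc5ccccc5)c(OCc5ccccc5)c6)c6cc(OCc5ccccc5)c(OCc5ccccc5)c(OCc5ccccc5)c6 | intermediate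
22 | epicatechin 3-O-gallate-(4β→6)-epicatechin 3-O-gallate-(4β→8)-epicatechin 3-O-gallate | O=C(O[C@@H]1[C@@H](c2c(O)cc3c(c2O)[C@H](c2c(O)cc(O)c4c2O[C@H](c2ccc(O)c(O)c2)[C@H](OC(=O)c2cc(O)c(O)c(O)c2)C4)[C@@H](OC(=O)c2cc(O)c(O)c(O)c2)[C@@H](c2ccc(O)c(O)c2)O3)c2c(O)cc(O)cc2O[C@@H]1c1ccc(O)c(O)c1)c1cc(O)c(O)c(O)c1 | target

## Step count and least certain steps

Total: 15 steps. Longest linear sequence: 13 steps (1, 2, 3, 5, 6, 7, 8, 10, 11, 12, 13, 14, 15, starting from 1).

**Step 11 (key step, proposed new method).**
- Oxidation may start at the wrong π system, a catechol ether or ring A of unit 2, followed by loss of a doubly benzylic proton and methanol capture, which would methoxylate or cleave an interflavan position.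
- The radical cation may be deprotonated at the ether carbon (benzylic, allylic to the enol ether, oxygen-bearing) before it cyclises, which would fragment the aryl ether.
- The product ring is more electron-rich than the starting cap and may be oxidised further.
- Fallback by known chemistry: the electrochemical closure is abandoned and an intact unit 3 is attached. Starting from 9, thiophilic activation with AgBF4 in THF in the presence of an excess of 2, which is nucleophilic at C8, should form the 4β→8 bond directly. This returns to the route at 20; no new compound is made.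

**Step 7.**
- Attack by the hindered, bromine-deactivated C6 of 8 may be so slow that the cation from 6 decays.
- The acid liberated may ionise the sulfide of 8, which would scramble the leaving groups and let 8 condense with itself.
- Fallback: the order of the two activations is reversed. From 6, exchange with benzyl mercaptan (TMSOTf catalysis) gives the 6,8-dibromo-4β-(benzylthio) gallate F1. F1 is ionised with AgBF4, buffered by 2,6-di-tert-butyl-4-methylpyridine, in the presence of 7, whose C4 ether is inert to the soft activator. This gives the dimer carrying 4β-(2-ethoxyethoxy) on unit 2, F2. F2 is then capped with 10 under TMSOTf, returning to the route at 11.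

**Step 8.**
- Alkylation of 10 may occur in part at the carbon para to the hydroxyl or on oxygen, and the product cap may be alkylated a second time. All of these come from the small difference between the nuclear positions of 10.
- Fallback: the cap is introduced with a nucleophile that has no regiochemical choice. From 9, AgBF4 and an excess of phloroglucinol give the dimer with the 2,4,6-trihydroxyphenyl cap F3. One equivalent of BnBr with K2CO3 benzylates the para hydroxyl, the one not flanked by the flavanyl group, to give the 4-(benzyloxy)-2,6-dihydroxyphenyl dimer F4. A Mitsunobu reaction with 15 at one of the two equivalent ortho hydroxyls gives the mono-ether phenol F5, and a final benzylation returns to the route at 16.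

**Step 10.**
- The hindered phenol may fail to displace the activated alcohol.
- The alkoxyphosphonium ion of the electron-rich benzylic alcohol may ionise to a 2-methoxyallyl cation, which would be captured at the wrong terminus or on carbon.
- The enol ether may be hydrolysed during isolation.
- Fallback: the ether bond is made by SN2 on an α-halo ketone and the enol ether is installed afterwards. From 15, dilute aqueous acid gives 1-[3,4-bis(benzyloxy)phenyl]-1-hydroxypropan-2-one F6, and an Appel reaction (PPh3, CBr4) gives 1-[3,4-bis(benzyloxy)phenyl]-1-bromopropan-2-one F7. Phenol 11 is alkylated with F7 (K2CO3, acetone) to the α-aryloxy ketone F8. Trimethyl orthoformate and methanol with catalytic pyridinium tosylate give the dimethyl ketal F9. Elimination of methanol with TMSOTf and iPr2NEt towards the methyl group returns to the route at 16.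

**Step 13.**
- Discrimination between the carbonyl faces may be poor, because the catalyst meets a ketone without an aryl group on the carbonyl carbon.
- Epimerisation at C2 in the formate medium may be slower than reduction. Both would lead to a mixture of the two cis diastereomers at unit 3.
- Fallback: substrate control replaces catalyst control. From 19, LiBH(s-Bu)3 in THF at −78 °C delivers hydride anti to the C2 aryl group and should give only 2,3-cis alcohols, namely 20 and its unit 3 (2S,3S) diastereomer F10. These are separated by chromatography. F10 is returned to 19 by Dess–Martin oxidation and base equilibration (DBU), and the sequence comes back to the route at 20.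

## Further compounds

F0 | step 11 | none | none
F1 | step 7 | (2R,3S)-5,7,3′,4′-tetra-O-benzyl-4β-(benzylthio)-6,8-dibromoflavan-3-yl 3,4,5-tris(benzyloxy)benzoate | O=C(O[C@@H]1[C@@H](SCc5ccccc5)c2c(OCc5ccccc5)c(Br)c(OCc5ccccc5)c(Br)c2O[C@@H]1c6ccc(OCc5ccccc5)c(OCc5ccccc5)c6)c6cc(OCc5ccccc5)c(OCc5ccccc5)c(OCc5ccccc5)c6
F2 | step 7 | dimer as 9 with 4β-(2-ethoxyethoxy) in place of benzylthio on unit 2 | O=C(O[C@@H]1[C@@H](c2c(OCc5ccccc5)c(Br)c3c(c2OCc5ccccc5)[C@H](OCCOCC)[C@@H](OC(=O)c6cc(OCc5ccccc5)c(OCc5ccccc5)c(OCc5ccccc5)c6)[C@@H](c6ccc(OCc5ccccc5)c(OCc5ccccc5)c6)O3)c2c(OCc5ccccc5)c(Br)c(OCc5ccccc5)c(Br)c2O[C@@H]1c6ccc(OCc5ccccc5)c(OCc5ccccc5)c6)c6cc(OCc5ccccc5)c(OCc5ccccc5)c(OCc5ccccc5)c6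
F3 | step 8 | dimer with 4β-(2,4,6-trihydroxyphenyl) cap on unit 2 | O=C(O[C@@H]1[C@@H](c2c(OCc5ccccc5)c(Br)c3c(c2OCc5ccccc5)[C@H](c2c(O)cc(O)cc2O)[C@@H](OC(=O)c6cc(OCc5ccccc5)c(OCc5ccccc5)c(OCc5ccccc5)c6)[C@@H](c6ccc(OCc5ccccc5)c(OCc5ccccc5)c6)O3)c2c(OCc5ccccc5)c(Br)c(OCc5ccccc5)c(Br)c2O[C@@H]1c6ccc(OCc5ccccc5)c(OCc5ccccc5)c6)c6cc(OCc5ccccc5)c(OCc5ccccc5)c(OCc5ccccc5)c6
F4 | step 8 | dimer with 4β-[4-(benzyloxy)-2,6-dihydroxyphenyl] cap on unit 2 | O=C(O[C@@H]1[C@@H](c2c(OCc5ccccc5)c(Br)c3c(c2OCc5ccccc5)[C@H](c2c(O)cc(OCc5ccccc5)cc2O)[C@@H](OC(=O)c6cc(OCc5ccccc5)c(OCc5ccccc5)c(OCc5ccccc5)c6)[C@@H](c6ccc(OCc5ccccc5)c(OCc5ccccc5)c6)O3)c2c(OCc5ccccc5)c(Br)c(OCc5ccccc5)c(Br)c2O[C@@H]1c6ccc(OCc5ccccc5)c(OCc5ccccc5)c6)c6cc(OCc5ccccc5)c(OCc5ccccc5)c(OCc5ccccc5)c6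
F5 | step 8 | dimer with cap 4-(benzyloxy)-2-hydroxy-6-{1-[3,4-bis(benzyloxy)phenyl]-2-methoxyallyloxy}phenyl | O=C(O[C@@H]1[C@@H](c2c(OCc5ccccc5)c(Br)c3c(c2OCc5ccccc5)[C@H](c2c(O)cc(OCc5ccccc5)cc2OC(c6ccc(OCc5ccccc5)c(OCc5ccccc5)c6)C(OC)=C)[C@@H](OC(=O)c6cc(OCc5ccccc5)c(OCc5ccccc5)c(OCc5ccccc5)c6)[C@@H](c6ccc(OCc5ccccc5)c(OCc5ccccc5)c6)O3)c2c(OCc5ccccc5)c(Br)c(OCc5ccccc5)c(Br)c2O[C@@H]1c6ccc(OCc5ccccc5)c(OCc5ccccc5)c6)c6cc(OCc5ccccc5)c(OCc5ccccc5)c(OCc5ccccc5)c6
F6 | step 10 | 1-[3,4-bis(benzyloxy)phenyl]-1-hydroxypropan-2-one (racemic) | CC(=O)C(O)c1ccc(OCc2ccccc2)c(OCc2ccccc2)c1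
F7 | step 10 | 1-[3,4-bis(benzyloxy)phenyl]-1-bromopropan-2-one (racemic) | CC(=O)C(Br)c1ccc(OCc2ccccc2)c(OCc2ccccc2)c1
F8 | step 10 | dimer with cap 2,4-bis(benzyloxy)-6-{1-[3,4-bis(benzyloxy)phenyl]-2-oxopropoxy}phenyl | O=C(O[C@@H]1[C@@H](c2c(OCc5ccccc5)c(Br)c3c(c2OCc5ccccc5)[C@H](c2c(OCc5ccccc5)cc(OCc5ccccc5)cc2OC(c6ccc(OCc5ccccc5)c(OCc5ccccc5)c6)C(C)=O)[C@@H](OC(=O)c6cc(OCc5ccccc5)c(OCc5ccccc5)c(OCc5ccccc5)c6)[C@@H](c6ccc(OCc5ccccc5)c(OCc5ccccc5)c6)O3)c2c(OCc5ccccc5)c(Br)c(OCc5ccccc5)c(Br)c2O[C@@H]1c6ccc(OCc5ccccc5)c(OCc5ccccc5)c6)c6cc(OCc5ccccc5)c(OCc5ccccc5)c(OCc5ccccc5)c6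
F9 | step 10 | dimer with cap 2,4-bis(benzyloxy)-6-{1-[3,4-bis(benzyloxy)phenyl]-2,2-dimethoxypropoxy}phenyl | O=C(O[C@@H]1[C@@H](c2c(OCc5ccccc5)c(Br)c3c(c2OCc5ccccc5)[C@H](c2c(OCc5ccccc5)cc(OCc5ccccc5)cc2OC(c6ccc(OCc5ccccc5)c(OCc5ccccc5)c6)C(C)(OC)OC)[C@@H](OC(=O)c6cc(OCc5ccccc5)c(OCc5ccccc5)c(OCc5ccccc5)c6)[C@@H](c6ccc(OCc5ccccc5)c(OCc5ccccc5)c6)O3)c2c(OCc5ccccc5)c(Br)c(OCc5ccccc5)c(Br)c2O[C@@H]1c6ccc(OCc5ccccc5)c(OCc5ccccc5)c6)c6cc(OCc5ccccc5)c(OCc5ccccc5)c(OCc5ccccc5)c6
F10 | step 13 | diastereomer of 20 with unit 3 as (2S,3S)-flavan-3-ol | O=C(O[C@@H]1[C@@H](c2c(OCc5ccccc5)c(Br)c3c(c2OCc5ccccc5)[C@H](c2c(OCc5ccccc5)cc(OCc5ccccc5)c4c2O[C@@H](c6ccc(OCc5ccccc5)c(OCc5ccccc5)c6)[C@@H](O)C4)[C@@H](OC(=O)c6cc(OCc5ccccc5)c(OCc5ccccc5)c(OCc5ccccc5)c6)[C@@H](c6ccc(OCc5ccccc5)c(OCc5ccccc5)c6)O3)c2c(OCc5ccccc5)c(Br)c(OCc5ccccc5)c(Br)c2O[C@@H]1c6ccc(OCc5ccccc5)c(OCc5ccccc5)c6)c6cc(OCc5ccccc5)c(OCc5ccccc5)c(OCc5ccccc5)c6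
A1 | alternative 1 | 5-(allyloxy)-3-(benzyloxy)-2-(trimethylsilyl)phenyl trifluoromethanesulfonate | C=CCOc1cc(OCc2ccccc2)c([Si](C)(C)C)c(OS(=O)(=O)C(F)(F)F)c1
A2 | alternative 1 | 3-[3,4-bis(benzyloxy)phenyl]-3-[3,5-bis(benzyloxy)phenoxy]-2-{[3,4,5-tris(benzyloxy)benzoyl]oxy}propanoic acid with the configuration of C3 and C2 of unit 1 | OC(=O)[C@@H](OC(=O)c6cc(OCc5ccccc5)c(OCc5ccccc5)c(OCc5ccccc5)c6)[C@@H](c6ccc(OCc5ccccc5)c(OCc5ccccc5)c6)Oc3cc(OCc5ccccc5)cc(OCc5ccccc5)c3
A3 | alternative 1 | ortho-hydroxyaryl ketone joining C6 of the future ring A of unit 2 to the future C4 of unit 1 | C=CCOc1cc(OCc2ccccc2)c(C(=O)[C@@H](OC(=O)c6cc(OCc5ccccc5)c(OCc5ccccc5)c(OCc5ccccc5)c6)[C@@H](c6ccc(OCc5ccccc5)c(OCc5ccccc5)c6)Oc3cc(OCc5ccccc5)cc(OCc5ccccc5)c3)c(O)c1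
A4 | alternative 2 | 3-(allyloxy)cyclobut-2-en-1-one | O=C1CC(OCC=C)=C1
A5 | alternative 2 | 5,7,3′,4′-tetra-O-benzyl-3-O-(tert-butyldimethylsilyl)-4β-[(triisopropylsilyloxy)ethynyl]epicatechin | CC(C)(C)[Si](C)(C)O[C@@H]1[C@@H](C#CO[Si](C(C)C)(C(C)C)C(C)C)c2c(OCc5ccccc5)cc(OCc5ccccc5)cc2O[C@@H]1c6ccc(OCc5ccccc5)c(OCc5ccccc5)c6
A6 | alternative 2 | unit 1 carrying at C4 the new ring A of unit 2 with free hydroxyl, triisopropylsilyl ether and allyl ether | CC(C)(C)[Si](C)(C)O[C@@H]1[C@@H](c3c(O)cc(OCC=C)cc3O[Si](C(C)C)(C(C)C)C(C)C)c2c(OCc5ccccc5)cc(OCc5ccccc5)cc2O[C@@H]1c6ccc(OCc5ccccc5)c(OCc5ccccc5)c6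
A7 | alternative 3 | 4-(allyloxy)-2,6-bis(benzyloxy)benzaldehyde | O=Cc1c(OCc2ccccc2)cc(OCC=C)cc1OCc1ccccc1
A8 | alternative 3 | (Z)-2-[3,4-bis(benzyloxy)phenyl]ethenyl 3,4,5-tris(benzyloxy)benzoate | O=C(O/C=C\c1ccc(OCc2ccccc2)c(OCc2ccccc2)c1)c1cc(OCc2ccccc2)c(OCc2ccccc2)c(OCc2ccccc2)c1
A9 | alternative 3 | protected unit 1 gallate carrying at C4 the symmetric 4-(allyloxy)-2,6-bis(benzyloxy)phenyl ring | O=C(O[C@@H]1[C@@H](c3c(OCc5ccccc5)cc(OCC=C)cc3OCc5ccccc5)c2c(OCc5ccccc5)cc(OCc5ccccc5)cc2O[C@@H]1c6ccc(OCc5ccccc5)c(OCc5ccccc5)c6)c6cc(OCc5ccccc5)c(OCc5ccccc5)c(OCc5ccccc5)c6
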